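A direct plan would desymmetrise the ring A triol as mono-silyl ether A1, lithiate its bis-acetal and add the chain aldehyde to give carbinol A2, dehydrate A2 to the E-styrene, build 2'-hydroxychalcone A3 and close ring C by asymmetric oxa-Michael addition. Its weakest steps would be:
- the statistical mono-protection of a symmetric triol, which would cost length and material without adding complexity;
- the carbinol dehydration, which would spend two operations on one double bond and could divert into cation–olefin cyclisation;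
- the chalcone ring closure, which would be reversible, hard to make enantioselective, and a channel for racemisation at C2.

The route rests on cutting the C2–C1' bond. Rings A and C are taken together as a flat, achiral 4H-chromen-4-one that already carries the C6 chain, and ring B is delivered last to C2 by rhodium-catalysed enantioselective 1,4-addition of an arylboronic acid to the C2=C3 enol-ether double bond. One operation thus joins the third ring and sets C2 under nearly neutral conditions, with no chalcone and no oxa-Michael equilibrium. The chain is attached in a single Heck reaction of (S)-β-citronellene at C6, a position fixed by iodination ortho to the hydrogen-bonded 5-OH, so that neither a statistical protection nor a carbinol dehydration is needed.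

Key step: step 5

Assumption: the (S)-configured biaryl bisphosphine is taken to deliver the aryl group to the face of C2 that gives 2S, by analogy with (S)-BINAP and 2-cyclohexenone (same enone face). If the sense were opposite, the (R)-ligand would be used with nothing else changed. Compounds 1, 5 and 7 are taken as catalogue compounds.

Step 1
Reactants: 1 5,7-dihydroxy-4H-chromen-4-one
Product: 2 5-hydroxy-7-(methoxymethoxy)-4H-chromen-4-one
Conditions: MOMCl (1.05 equiv), K2CO3, acetone, 0 °C to rt
Reagents that add atoms: chloromethyl methyl ether (MOMCl), COCCl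
Why: Williamson-type O-alkylation (acetal formation) should occur only at the more acidic, non-chelated 7-OH, because the 5-OH is held in a hydrogen bond to the C4 carbonyl.

Step 2
Reactants: 2 5-hydroxy-7-(methoxymethoxy)-4H-chromen-4-one
Product: 3 5-hydroxy-6-iodo-7-(methoxymethoxy)-4H-chromen-4-one
Conditions: NIS (1.05 equiv), DMF, 0 °C to rt, dark
Reagents that add atoms: N-iodosuccinimide (NIS), O=C1CCC(=O)N1I
Why: Electrophilic aromatic iodination of a chelated 5-hydroxy-7-alkoxy chromone is known to enter C6, ortho to the free hydroxyl, and not C8, so the site of the chain is fixed here without recourse to symmetry.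

Step 3
Reactants: 3 5-hydroxy-6-iodo-7-(methoxymethoxy)-4H-chromen-4-one
Product: 4 6-iodo-5,7-bis(methoxymethoxy)-4H-chromen-4-one
Conditions: NaH, DMF, 0 °C; then MOMCl, 0 °C to rt
Reagents that add atoms: chloromethyl methyl ether (MOMCl), COCCl
Why: Williamson O-alkylation of the sodium phenoxide with the small MOM chloride masks the chelated 5-OH, so that no phenoxide deactivates the enone in step 5 and no ortho-hydroxystyrene, which is prone to ortho-quinone methide formation, is ever heated.

Step 4
Reactants: 4 6-iodo-5,7-bis(methoxymethoxy)-4H-chromen-4-one; 5 (3S)-3,7-dimethylocta-1,6-diene ((S)-β-citronellene)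
Product: 6 6-[(1E,3S)-3,7-dimethylocta-1,6-dien-1-yl]-5,7-bis(methoxymethoxy)-4H-chromen-4-one
Conditions: 5 (4 equiv), Pd2(dba)3 (3 mol %), [HP(t-Bu)3]BF4 (12 mol %), Cy2NMe, 1,4-dioxane, 70 °C
Reagents that add atoms: none
Why: Mizoroki–Heck reaction, in which oxidative addition of the C6–I bond to zerovalent palladium, syn-insertion of the monosubstituted alkene with the hindered aryl group at the terminal carbon and β-hydride elimination toward the benzylic carbon should give the conjugated E-alkene, while the allylic stereocentre is carried over unchanged from 5 because the amine base removes the palladium hydride before it can re-insert.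

Step 5
Reactants: 6 6-[(1E,3S)-3,7-dimethylocta-1,6-dien-1-yl]-5,7-bis(methoxymethoxy)-4H-chromen-4-one; 7 (4-{[tert-butyl(dimethyl)silyl]oxy}phenyl)boronic acid
Product: 8 (2S)-2-(4-{[tert-butyl(dimethyl)silyl]oxy}phenyl)-6-[(1E,3S)-3,7-dimethylocta-1,6-dien-1-yl]-5,7-bis(methoxymethoxy)-2,3-dihydro-4H-chromen-4-one
Conditions: 7 (3 equiv), [RhCl(C2H4)2]2 (2.5 mol %), (S)-MeO-F12-BIPHEP [(S)-6,6'-dimethoxy-2,2'-bis{bis(3,4,5-trifluorophenyl)phosphanyl}-1,1'-biphenyl] (5.5 mol %), aq. KOH (0.2 equiv), toluene, 25 °C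
Reagents that add atoms: none
Why: Transmetalation from boron gives an aryl–rhodium species (monovalent rhodium) that coordinates the C2=C3 double bond of 6 and inserts it with the aryl group going to C2, and the resulting oxa-π-allyl rhodium enolate is protonated by water to release the ketone and the hydroxo-rhodium catalyst. The closest known reaction type is the Hayashi–Miyaura 1,4-addition of arylboronic acids to chromones, which gives 2-aryl-chroman-4-ones directly. No ring is closed, since ring C is already in place; the step forms the C2–C1' bond that joins ring B to the bicyclic core. The only new stereocentre, C2, is set by the chiral bisphosphine, which blocks one face of the flat enone during carborhodation (catalyst control; the C3'' centre is remote and should not interfere). The step needs 1,4- over 1,2-selectivity, secured by the non-polar medium and by the peri 5-OMOM group that shields the C4 carbonyl of the product, and chemoselectivity for the enone, secured because the hindered 1,2-disubstituted styrene and the trisubstituted alkene are far poorer acceptors for aryl–rhodium than the enone. Configurational stability at C2 rests on fast protonation of the enolate and on the sub-stoichiometric hydroxide, which should not open ring C of a 5-O-alkylated flavanone at 25 °C.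

Step 6
Reactants: 8 (2S)-2-(4-{[tert-butyl(dimethyl)silyl]oxy}phenyl)-6-[(1E,3S)-3,7-dimethylocta-1,6-dien-1-yl]-5,7-bis(methoxymethoxy)-2,3-dihydro-4H-chromen-4-one
Product: 10 (2S)-6-[(1E,3S)-3,7-dimethylocta-1,6-dien-1-yl]-5,7-dihydroxy-2-(4-hydroxyphenyl)-2,3-dihydro-4H-chromen-4-one, via bis(trimethylsilyl) ether 9 (not isolated)
Conditions: TMSOTf, 2,2'-bipyridyl, CH2Cl2, 0 °C to rt; then TBAF/AcOH (1:1), THF, 0 °C; pH 7 buffer
Reagents that add atoms: none
Why: Silyl triflate/2,2'-bipyridyl cleavage of the aromatic MOM ethers (transfer of the methoxymethyl group to nitrogen, aryl trimethylsilyl ether formation) followed by buffered fluoride desilylation should free all three phenols without Brønsted acid, which would cyclise the ortho-hydroxystyrene onto the remote alkene, and without free base, which would open ring C and erase C2.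

**Compound list**

1 | 5,7-dihydroxy-4H-chromen-4-one (5,7-dihydroxychromone) | Oc1cc(O)c2C(=O)C=COc2c1 | starting material
2 | 5-hydroxy-7-(methoxymethoxy)-4H-chromen-4-one | COCOc1cc(O)c2C(=O)C=COc2c1 | intermediate
3 | 5-hydroxy-6-iodo-7-(methoxymethoxy)-4H-chromen-4-one | COCOc1cc2OC=CC(=O)c2c(O)c1I | intermediate
4 | 6-iodo-5,7-bis(methoxymethoxy)-4H-chromen-4-one | COCOc1cc2OC=CC(=O)c2c(OCOC)c1I | intermediate
5 | (3S)-3,7-dimethylocta-1,6-diene ((S)-β-citronellene) | CC(C)=CCC[C@H](C)C=C | starting material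
6 | 6-[(1E,3S)-3,7-dimethylocta-1,6-dien-1-yl]-5,7-bis(methoxymethoxy)-4H-chromen-4-one | CC(C)=CCC[C@H](C)/C=C/c1c(OCOC)cc2OC=CC(=O)c2c1OCOC | intermediate
7 | (4-{[tert-butyl(dimethyl)silyl]oxy}phenyl)boronic acid | CC(C)(C)[Si](C)(C)Oc1ccc(cc1)B(O)O | starting material
8 | (2S)-2-(4-{[tert-butyl(dimethyl)silyl]oxy}phenyl)-6-[(1E,3S)-3,7-dimethylocta-1,6-dien-1-yl]-5,7-bis(methoxymethoxy)-2,3-dihydro-4H-chromen-4-one | CC(C)=CCC[C@H](C)/C=C/c1c(OCOC)cc2c(c1OCOC)C(=O)C[C@@H](c1ccc(O[Si](C)(C)C(C)(C)C)cc1)O2 | intermediate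
9 | (2S)-2-(4-{[tert-butyl(dimethyl)silyl]oxy}phenyl)-6-[(1E,3S)-3,7-dimethylocta-1,6-dien-1-yl]-5,7-bis[(trimethylsilyl)oxy]-2,3-dihydro-4H-chromen-4-one | CC(C)=CCC[C@H](C)/C=C/c1c(O[Si](C)(C)C)cc2c(c1O[Si](C)(C)C)C(=O)C[C@@H](c1ccc(O[Si](C)(C)C(C)(C)C)cc1)O2 | intermediate
10 | (2S)-6-[(1E,3S)-3,7-dimethylocta-1,6-dien-1-yl]-5,7-dihydroxy-2-(4-hydroxyphenyl)-2,3-dihydro-4H-chromen-4-one | CC(C)=CCC[C@H](C)/C=C/c1c(O)cc2c(c1O)C(=O)C[C@@H](c1ccc(O)cc1)O2 | target

Total step count: 6. Longest linear sequence: 6 steps (1 to 10).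

Steps most likely to fail:

Step 5. The electron-rich, 5-alkoxylated enone may undergo carborhodation too slowly, so that protodeboronation of 7 takes over, or the facial selectivity may be insufficient. The fallback would separate bond formation from stereocontrol. Chromone 6 would be arylated with 7 under the more active achiral catalyst [Rh(OH)(cod)]2 (dioxane/H2O, 40 °C) to give the C2-epimer mixture (2RS)-2-(4-{[tert-butyl(dimethyl)silyl]oxy}phenyl)-6-[(1E,3S)-3,7-dimethylocta-1,6-dien-1-yl]-5,7-bis(methoxymethoxy)-2,3-dihydro-4H-chromen-4-one F1. This mixture would be resolved kinetically by asymmetric transfer hydrogenation (RuCl(p-cymene)[(R,R)-TsDPEN], HCO2H/Et3N, rt; the catalyst enantiomer is chosen so that the 2R epimer reacts). The 2R epimer should be reduced to the cis alcohol (2R,4R)-2-(4-{[tert-butyl(dimethyl)silyl]oxy}phenyl)-6-[(1E,3S)-3,7-dimethylocta-1,6-dien-1-yl]-5,7-bis(methoxymethoxy)-3,4-dihydro-2H-chromen-4-ol F2 and removed by chromatography, leaving the 2S ketone, compound 8.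

Step 4. β-Hydride elimination may go toward C3'' instead of the benzylic carbon, giving the deconjugated isomer and, after re-insertion, erosion of the C3'' configuration, or insertion may be sluggish at the doubly ortho-substituted aryl–palladium centre. The fallback would fix the E geometry in the coupling partner. (3S)-3,7-Dimethyloct-6-enal ((S)-citronellal) F3 would be converted into (3S)-3,7-dimethyloct-6-en-1-yne F4 by nonaflation–elimination (C4F9SO2F, phosphazene base, DMF). The alkyne would be hydroborated with pinacolborane under Cp2Zr(H)Cl catalysis to 2-[(1E,3S)-3,7-dimethylocta-1,6-dien-1-yl]-4,4,5,5-tetramethyl-1,3,2-dioxaborolane F5. Suzuki–Miyaura coupling of F5 with iodide 4 (Pd(OAc)2, SPhos, K3PO4, THF/H2O, 40 °C) would return to compound 6.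

Step 6. The Lewis acid may trigger cation–olefin cyclisation of the chain or ionise the benzylic C2–O1 bond, with loss of configuration, during acetal cleavage. The fallback would be an end game that needs fluoride only. The acetals of iodide 4, which carries neither the chain nor C2, would be cleaved with HCl in methanol to 5,7-dihydroxy-6-iodo-4H-chromen-4-one F6. Silylation (TBSOTf, 2,6-lutidine, CH2Cl2) would give 5,7-bis{[tert-butyl(dimethyl)silyl]oxy}-6-iodo-4H-chromen-4-one F7. Heck coupling with 5 as in step 4 would give 5,7-bis{[tert-butyl(dimethyl)silyl]oxy}-6-[(1E,3S)-3,7-dimethylocta-1,6-dien-1-yl]-4H-chromen-4-one F8. Arylation with 7 as in step 5 would give (2S)-5,7-bis{[tert-butyl(dimethyl)silyl]oxy}-2-(4-{[tert-butyl(dimethyl)silyl]oxy}phenyl)-6-[(1E,3S)-3,7-dimethylocta-1,6-dien-1-yl]-2,3-dihydro-4H-chromen-4-one F9, from which TBAF/AcOH (THF, 0 °C) would free target 10 directly.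

**Further compounds**

F1 | step 5 | (2RS)-2-(4-{[tert-butyl(dimethyl)silyl]oxy}phenyl)-6-[(1E,3S)-3,7-dimethylocta-1,6-dien-1-yl]-5,7-bis(methoxymethoxy)-2,3-dihydro-4H-chromen-4-one (both C2 epimers) | CC(C)=CCC[C@H](C)/C=C/c1c(OCOC)cc2c(c1OCOC)C(=O)CC(c1ccc(O[Si](C)(C)C(C)(C)C)cc1)O2
F2 | step 5 | (2R,4R)-2-(4-{[tert-butyl(dimethyl)silyl]oxy}phenyl)-6-[(1E,3S)-3,7-dimethylocta-1,6-dien-1-yl]-5,7-bis(methoxymethoxy)-3,4-dihydro-2H-chromen-4-ol | CC(C)=CCC[C@H](C)/C=C/c1c(OCOC)cc2c(c1OCOC)[C@H](O)C[C@H](c1ccc(O[Si](C)(C)C(C)(C)C)cc1)O2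
F3 | step 4 | (3S)-3,7-dimethyloct-6-enal ((S)-citronellal) | CC(C)=CCC[C@H](C)CC=O
F4 | step 4 | (3S)-3,7-dimethyloct-6-en-1-yne | CC(C)=CCC[C@H](C)C#C
F5 | step 4 | 2-[(1E,3S)-3,7-dimethylocta-1,6-dien-1-yl]-4,4,5,5-tetramethyl-1,3,2-dioxaborolane | CC(C)=CCC[C@H](C)/C=C/B1OC(C)(C)C(C)(C)O1
F6 | step 6 | 5,7-dihydroxy-6-iodo-4H-chromen-4-one | Oc1cc2OC=CC(=O)c2c(O)c1I
F7 | step 6 | 5,7-bis{[tert-butyl(dimethyl)silyl]oxy}-6-iodo-4H-chromen-4-one | CC(C)(C)[Si](C)(C)Oc1cc2OC=CC(=O)c2c(O[Si](C)(C)C(C)(C)C)c1I
F8 | step 6 | 5,7-bis{[tert-butyl(dimethyl)silyl]oxy}-6-[(1E,3S)-3,7-dimethylocta-1,6-dien-1-yl]-4H-chromen-4-one | CC(C)=CCC[C@H](C)/C=C/c1c(O[Si](C)(C)C(C)(C)C)cc2OC=CC(=O)c2c1O[Si](C)(C)C(C)(C)C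
F9 | step 6 | (2S)-5,7-bis{[tert-butyl(dimethyl)silyl]oxy}-2-(4-{[tert-butyl(dimethyl)silyl]oxy}phenyl)-6-[(1E,3S)-3,7-dimethylocta-1,6-dien-1-yl]-2,3-dihydro-4H-chromen-4-one | CC(C)=CCC[C@H](C)/C=C/c1c(O[Si](C)(C)C(C)(C)C)cc2c(c1O[Si](C)(C)C(C)(C)C)C(=O)C[C@@H](c1ccc(O[Si](C)(C)C(C)(C)C)cc1)O2
A1 | direct plan | 5-{[tri(propan-2-yl)silyl]oxy}benzene-1,3-diol | Oc1cc(O)cc(O[Si](C(C)C)(C(C)C)C(C)C)c1
A2 | direct plan | (1RS,3S)-1-{2,6-bis(methoxymethoxy)-4-[tri(propan-2-yl)silyloxy]phenyl}-3,7-dimethyloct-6-en-1-ol | CC(C)=CCC[C@H](C)CC(O)c1c(OCOC)cc(O[Si](C(C)C)(C(C)C)C(C)C)cc1OCOC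
A3 | direct plan | (2E)-1-{3-[(1E,3S)-3,7-dimethylocta-1,6-dien-1-yl]-6-hydroxy-2,4-bis(methoxymethoxy)phenyl}-3-[4-(methoxymethoxy)phenyl]prop-2-en-1-one | CC(C)=CCC[C@H](C)/C=C/c1c(OCOC)cc(O)c(C(=O)/C=C/c2ccc(OCOC)cc2)c1OCOC
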